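Ring B (the quinone: C1' on the chroman, C2'=O, C3'–OMe, C4'–OMe, C5'=O, C6'–H) is cut into a four-carbon unit C3'–C2'–C1'–C6' and a two-carbon unit C4'–C5'. A 2,4-dichlorocyclobutenone carrying the (S)-chroman supplies the first, (Z)-tributyl(2-methoxyvinyl)stannane the second. One palladium-catalysed operation joins C6' to C5' by cross-coupling and, after electrocyclic opening of the four-membered ring, closes C3'–C4' to a chlorophenol. The step exploits the run of four oxygen-bearing carbons C2'–C5' next to the single ring hydrogen at C6': the cyclobutenone carbonyl becomes O–C3', the stannane brings MeO–C4', chloride marks C2', and C5' is oxidised last. C3 is set by iridium-catalysed hydrogenation.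

Key step: step 8

Remark: C3 of the target is S (priorities C2 > C1' > C4 > H); 4-(benzyloxy)-3,5-dimethoxybenzaldehyde (the benzyl ether of syringaldehyde) is taken as a commercial starting material.

Step 1
Reactants: 1 4-(benzyloxy)-3,5-dimethoxybenzaldehyde
Product: 5 4-(benzyloxy)-2-hydroxy-3,5-dimethoxybenzaldehyde, via lithium amino alkoxide 2 (not isolated), via ortho-lithiated alkoxide 3 (not isolated), via aryl silyl ether 4 (not isolated)
Conditions: LiN(Me)CH2CH2NMe2 (1.1 equiv, from the amine and n-BuLi), THF, −20 °C; n-BuLi (3 equiv), −20 °C; Me3SiOOSiMe3, −78 to 0 °C; 1 M HCl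
Reagents that add atoms: bis(trimethylsilyl) peroxide, C[Si](C)(C)OO[Si](C)(C)C
Why: Directed ortho-metalation through the in situ lithium α-amino alkoxide should lithiate the position between the masked formyl group and the 3-methoxy group (the two ortho positions are equivalent), and electrophilic hydroxylation of the aryllithium with the silyl peroxide while the aldehyde is still masked avoids Dakin cleavage of the product.

Step 2
Reactants: 5 4-(benzyloxy)-2-hydroxy-3,5-dimethoxybenzaldehyde; 6 tert-butyl acrylate
Product: 7 tert-butyl 7-(benzyloxy)-6,8-dimethoxy-2H-chromene-3-carboxylate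
Conditions: DABCO (1 equiv), CHCl3/H2O, rt
Reagents that add atoms: none
Why: Oxa-Michael addition of the phenol to the acrylate followed by intramolecular aldol condensation (Baylis–Hillman-type chromene annulation) should give the 2H-chromene-3-carboxylate, the tert-butyl ester suppressing lactonisation to a coumarin.

Step 3
Reactants: 7 tert-butyl 7-(benzyloxy)-6,8-dimethoxy-2H-chromene-3-carboxylate
Product: 8 tert-butyl (R)-7-(benzyloxy)-6,8-dimethoxychroman-3-carboxylate
Conditions: [Ir(cod)(tBu-PHOX)]BArF (1 mol %, ligand antipode chosen for the R ester), H2 (50 bar), CH2Cl2, rt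
Reagents that add atoms: none
Why: Iridium–phosphinooxazoline catalysed asymmetric hydrogenation of the trisubstituted, aryl-conjugated C3=C4 bond (a cyclic α-substituted cinnamate) should set C3 by catalyst control of the face of hydrogen delivery, and the benzyl ether is inert to this catalyst.

Step 4
Reactants: 8 tert-butyl (R)-7-(benzyloxy)-6,8-dimethoxychroman-3-carboxylate
Product: 10 (S)-7-(benzyloxy)-3-ethynyl-6,8-dimethoxychroman, via aldehyde 9 (not isolated)
Conditions: i-Bu2AlH (1.1 equiv), CH2Cl2, −78 °C; then MeOH, K2CO3, dimethyl (1-diazo-2-oxopropyl)phosphonate, −78 °C to rt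
Reagents that add atoms: dimethyl (1-diazo-2-oxopropyl)phosphonate (Ohira–Bestmann reagent), COP(=O)(OC)C(=[N+]=[N-])C(C)=O
Why: Partial reduction of the ester to aldehyde 9 and immediate Seyferth–Gilbert homologation with the Ohira–Bestmann reagent should give the terminal alkyne without isolating the epimerisable β-aryloxy aldehyde, so C3 keeps its configuration (the descriptor changes from R to S only by priority).

Step 5
Reactants: 10 (S)-7-(benzyloxy)-3-ethynyl-6,8-dimethoxychroman
Product: 12 3-[(S)-7-(benzyloxy)-6,8-dimethoxychroman-3-yl]-2,4-dichlorocyclobut-2-en-1-one (both C4 epimers), via 4,4-dichlorocyclobutenone 11 (not isolated)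
Conditions: Cl3CCOCl (2 equiv), zinc–copper couple Zn(Cu) (3 equiv), Et2O, rt to reflux; then continued stirring with the ZnCl2 formed (no POCl3 or DME added)
Reagents that add atoms: trichloroacetyl chloride, ClC(=O)C(Cl)(Cl)Cl
Why: [2+2] cycloaddition of in situ dichloroketene to the terminal alkyne should give the 3-substituted 4,4-dichlorocyclobutenone, and the zinc chloride left in solution should promote the known 1,3-chloride shift to the conjugated 2,4-dichloro isomer; the chroman stereocentre is a spectator and the new CHCl centre is destroyed in step 8.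

Step 6
Reactants: 13 chloroacetaldehyde dimethyl acetal
Product: 15 methoxyacetylene, via sodium methoxyacetylide 14 (not isolated)
Conditions: NaNH2 (3 equiv), NH3 (l), −33 °C; then saturated aqueous NH4Cl; distillation
Reagents that add atoms: none
Why: Twofold β-elimination (methanol, then hydrogen chloride) by sodium amide gives the sodium acetylide, which is protonated on work-up; this is the standard preparation of alkoxyacetylenes from haloacetals.

Step 7
Reactants: 15 methoxyacetylene; 16 tributyltin hydride
Product: 17 (Z)-tributyl(2-methoxyvinyl)stannane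
Conditions: AIBN (2 mol %), neat, sealed tube, 60 °C
Reagents that add atoms: none
Why: Radical hydrostannation of the alkoxyalkyne places tin on the terminal carbon and should give mainly the Z β-stannyl enol ether by kinetic anti addition, as for the ethoxy analogue; either alkene geometry is usable in step 8.

Step 8
Reactants: 12 3-[(S)-7-(benzyloxy)-6,8-dimethoxychroman-3-yl]-2,4-dichlorocyclobut-2-en-1-one; 17 (Z)-tributyl(2-methoxyvinyl)stannane
Product: 21 2-chloro-3-[(S)-7-(benzyloxy)-6,8-dimethoxychroman-3-yl]-6-methoxyphenol, via alkenylcyclobutenone 18 (not isolated), via dienylketene 19 (not isolated), via cyclohexadienone 20 (not isolated)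
Conditions: PdCl2(PhCN)2 (5 mol %), tri(2-furyl)phosphine (10 mol %), dioxane, 50 °C, then 100 °C
Reagents that add atoms: none
Why: Oxidative addition of zerovalent palladium to the allylic, α-keto C4–Cl bond of 12, transmetalation with 17 and reductive elimination at C4 (Stille coupling) give the 4-alkenylcyclobutenone 18, which on heating undergoes conrotatory 4π-electrocyclic ring opening to the dienylketene 19, disrotatory 6π-electrocyclisation to the cyclohexadienone 20 and tautomerisation to the phenol. The closest known reaction type is the palladium-catalysed cross-coupling/ring expansion of 4-chlorocyclobutenones with alkenylstannanes, whose thermal part is the electrocyclic cascade of the Danheiser benzannulation. The six-membered ring B is closed by 6π-electrocyclisation between the ketene carbon (C3') and the methoxy-bearing vinyl terminus (C4'), after the C6'–C5' bond has been made by the cross-coupling. No new stereocentre survives: the CHCl epimers converge, the sp3 carbon of 20 is lost on aromatisation, and C3 of the chroman is a spectator under these neutral conditions. The step needs coupling at the sp3 C4–Cl bond and not at the vinylic C2–Cl bond, which the much faster oxidative addition of the allylic α-chloroketone secures, and it needs the alkenyl group to rotate inward on ring opening, which the reversibility of the opening secures because only the Z dienylketene is drained by cyclisation.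

Step 9
Reactants: 21 2-chloro-3-[(S)-7-(benzyloxy)-6,8-dimethoxychroman-3-yl]-6-methoxyphenol
Product: 22 (S)-7-(benzyloxy)-3-(2-chloro-3,4-dimethoxyphenyl)-6,8-dimethoxychroman
Conditions: MeI (1.5 equiv), K2CO3, DMF, rt
Reagents that add atoms: methyl iodide, CI
Why: Williamson O-methylation of the only free phenol fixes the C3' oxygen as its methyl ether.

Step 10
Reactants: 22 (S)-7-(benzyloxy)-3-(2-chloro-3,4-dimethoxyphenyl)-6,8-dimethoxychroman
Product: 23 6-[(S)-7-(benzyloxy)-6,8-dimethoxychroman-3-yl]-2,3-dimethoxyphenol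
Conditions: Pd2(dba)3 (2 mol %), tBuBrettPhos (8 mol %), KOH (3 equiv), 1,4-dioxane/H2O, 100 °C; then 1 M HCl
Reagents that add atoms: potassium hydroxide, [K+].[OH-]
Why: Palladium-catalysed C–O coupling with hydroxide (Buchwald–Hartwig-type hydroxylation) with a bulky biarylphosphine that tolerates two ortho substituents should turn C2'–Cl into the phenol; no base-labile group is present and C3–H is not acidic enough to epimerise.

Step 11
Reactants: 23 6-[(S)-7-(benzyloxy)-6,8-dimethoxychroman-3-yl]-2,3-dimethoxyphenol
Product: 24 5-[(S)-7-(benzyloxy)-6,8-dimethoxychroman-3-yl]-2,3-dimethoxycyclohexa-2,5-diene-1,4-dione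
Conditions: (KSO3)2NO (2.5 equiv), KH2PO4, H2O/acetone, rt
Reagents that add atoms: potassium nitrosodisulfonate (Fremy's salt), [K+].[K+].[O]N(S(=O)(=O)[O-])S(=O)(=O)[O-]
Why: Teuber oxidation converts a phenol with a free para position into the para-quinone, here at C5', while the fully etherified ring A has no free hydroxyl and should not be attacked.

Step 12
Reactants: 24 5-[(S)-7-(benzyloxy)-6,8-dimethoxychroman-3-yl]-2,3-dimethoxycyclohexa-2,5-diene-1,4-dione
Product: 26 5-[(S)-7-hydroxy-6,8-dimethoxychroman-3-yl]-2,3-dimethoxycyclohexa-2,5-diene-1,4-dione (CNP0121136.1), via hydroquinone 25 (not isolated)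
Conditions: H2 (1 atm), palladium on carbon (Pd/C, 10 %), EtOAc, rt; filtration; then air (O2), rt
Reagents that add atoms: none
Why: Hydrogenolysis of the benzyl ether (with reduction of the quinone to hydroquinone 25) followed by autoxidation of the electron-rich hydroquinone should restore the quinone and leave the hindered 7-OH and C3 untouched.

Compound list
1 | 4-(benzyloxy)-3,5-dimethoxybenzaldehyde | O=Cc1cc(OC)c(OCc2ccccc2)c(OC)c1 | starting material
2 | lithium α-amino alkoxide from 1 and lithium N,N,N'-trimethylethylenediamide | [Li+].[O-]C(N(C)CCN(C)C)c1cc(OC)c(OCc2ccccc2)c(OC)c1 | intermediate (not isolated)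
3 | 2-lithio derivative of 2 | [Li+].[O-]C(N(C)CCN(C)C)c1cc(OC)c(OCc2ccccc2)c(OC)c1[Li] | intermediate (not isolated)
4 | 2-(trimethylsilyloxy) derivative of 2 | [Li+].[O-]C(N(C)CCN(C)C)c1cc(OC)c(OCc2ccccc2)c(OC)c1O[Si](C)(C)C | intermediate (not isolated)
5 | 4-(benzyloxy)-2-hydroxy-3,5-dimethoxybenzaldehyde | O=Cc1cc(OC)c(OCc2ccccc2)c(OC)c1O | intermediate
6 | tert-butyl acrylate | C=CC(=O)OC(C)(C)C | starting material
7 | tert-butyl 7-(benzyloxy)-6,8-dimethoxy-2H-chromene-3-carboxylate | CC(C)(C)OC(=O)C1=Cc2cc(OC)c(OCc3ccccc3)c(OC)c2OC1 | intermediate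
8 | tert-butyl (R)-7-(benzyloxy)-6,8-dimethoxychroman-3-carboxylate | CC(C)(C)OC(=O)[C@H]1COc2c(cc(OC)c(OCc3ccccc3)c2OC)C1 | intermediate
9 | (R)-7-(benzyloxy)-6,8-dimethoxychroman-3-carbaldehyde | O=C[C@H]1COc2c(cc(OC)c(OCc3ccccc3)c2OC)C1 | intermediate (not isolated)
10 | (S)-7-(benzyloxy)-3-ethynyl-6,8-dimethoxychroman | C#C[C@H]1COc2c(cc(OC)c(OCc3ccccc3)c2OC)C1 | intermediate
11 | 3-[(S)-7-(benzyloxy)-6,8-dimethoxychroman-3-yl]-4,4-dichlorocyclobut-2-en-1-one | O=C1C=C([C@H]2COc3c(cc(OC)c(OCc4ccccc4)c3OC)C2)C1(Cl)Cl | intermediate (not isolated)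
12 | 3-[(S)-7-(benzyloxy)-6,8-dimethoxychroman-3-yl]-2,4-dichlorocyclobut-2-en-1-one (C4 epimers) | O=C1C(Cl)=C([C@H]2COc3c(cc(OC)c(OCc4ccccc4)c3OC)C2)C1Cl | intermediate
13 | chloroacetaldehyde dimethyl acetal | COC(CCl)OC | starting material
14 | sodium methoxyacetylide | [Na+].[C-]#COC | intermediate (not isolated)
15 | methoxyacetylene | C#COC | intermediate
16 | tributyltin hydride | CCCC[SnH](CCCC)CCCC | starting material
17 | (Z)-tributyl(2-methoxyvinyl)stannane | CCCC[Sn](CCCC)(CCCC)/C=C\OC | intermediate
18 | 2-chloro-3-[(S)-7-(benzyloxy)-6,8-dimethoxychroman-3-yl]-4-[(Z)-2-methoxyvinyl]cyclobut-2-en-1-one | O=C1C(Cl)=C([C@H]2COc3c(cc(OC)c(OCc4ccccc4)c3OC)C2)C1/C=C\OC | intermediate (not isolated)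
19 | (3Z,5Z)-2-chloro-3-[(S)-7-(benzyloxy)-6,8-dimethoxychroman-3-yl]-6-methoxyhexa-1,3,5-trien-1-one (dienylketene) | O=C=C(Cl)/C([C@H]1COc2c(cc(OC)c(OCc3ccccc3)c2OC)C1)=C\C=C/OC | intermediate (not isolated)
20 | 2-chloro-3-[(S)-7-(benzyloxy)-6,8-dimethoxychroman-3-yl]-6-methoxycyclohexa-2,4-dien-1-one | O=C1C(Cl)=C([C@H]2COc3c(cc(OC)c(OCc4ccccc4)c3OC)C2)C=CC1OC | intermediate (not isolated)
21 | 2-chloro-3-[(S)-7-(benzyloxy)-6,8-dimethoxychroman-3-yl]-6-methoxyphenol | Oc1c(Cl)c([C@H]2COc3c(cc(OC)c(OCc4ccccc4)c3OC)C2)ccc1OC | intermediate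
22 | (S)-7-(benzyloxy)-3-(2-chloro-3,4-dimethoxyphenyl)-6,8-dimethoxychroman | COc1ccc([C@H]2COc3c(cc(OC)c(OCc4ccccc4)c3OC)C2)c(Cl)c1OC | intermediate
23 | 6-[(S)-7-(benzyloxy)-6,8-dimethoxychroman-3-yl]-2,3-dimethoxyphenol | COc1ccc([C@H]2COc3c(cc(OC)c(OCc4ccccc4)c3OC)C2)c(O)c1OC | intermediate
24 | 5-[(S)-7-(benzyloxy)-6,8-dimethoxychroman-3-yl]-2,3-dimethoxycyclohexa-2,5-diene-1,4-dione | COC1=C(OC)C(=O)C([C@H]2COc3c(cc(OC)c(OCc4ccccc4)c3OC)C2)=CC1=O | intermediate
25 | 5-[(S)-7-hydroxy-6,8-dimethoxychroman-3-yl]-2,3-dimethoxybenzene-1,4-diol | COc1c(O)cc([C@H]2COc3c(cc(OC)c(O)c3OC)C2)c(O)c1OC | intermediate (not isolated)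
26 | 5-[(S)-7-hydroxy-6,8-dimethoxychroman-3-yl]-2,3-dimethoxycyclohexa-2,5-diene-1,4-dione | COC1=C(OC)C(=O)C([C@H]2COc3c(cc(OC)c(O)c3OC)C2)=CC1=O | target

Total step count: 12 (steps 6 and 7 prepare the stannane).
Longest linear sequence: 10 steps (steps 1–5 and 8–12).

Steps most likely to fail

Step 8 (key step). The β-alkoxyvinylstannane may be lost by protodestannylation, transmetalation next to the secondary chroman substituent may be slow, or the ketene may be intercepted before it cyclises. The fallback builds ring B by a different, known ring expansion and gives up the two-bond construction. Setting out from alkyne 10, deprotonation with n-BuLi (THF, −78 °C) and 1,2-addition of the lithium acetylide to dimethyl squarate would give 4-{[(S)-7-(benzyloxy)-6,8-dimethoxychroman-3-yl]ethynyl}-4-hydroxy-2,3-dimethoxycyclobut-2-en-1-one F1 as a mixture of carbinol epimers. Heating F1 in p-xylene (138 °C) should open it to the alkynylketene, which cyclises with hydrogen transfer (Moore rearrangement) to the protected quinone 24, where the route is rejoined before step 12.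

Step 10. Oxidative addition into the electron-rich aryl chloride flanked by a methoxy group and the chroman may be too slow, so that hydrodechlorination or catalyst decay dominates. The fallback replaces direct C–O coupling by C–B bond formation and oxidation. Setting out from 22, Miyaura borylation (Pd2(dba)3, XPhos, bis(pinacolato)diboron, KOAc, dioxane, 100 °C) would give 2-{6-[(S)-7-(benzyloxy)-6,8-dimethoxychroman-3-yl]-2,3-dimethoxyphenyl}-4,4,5,5-tetramethyl-1,3,2-dioxaborolane F2. Oxidation of F2 with NaBO3·4H2O in THF/H2O should return the route at phenol 23.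

Step 3. Facial discrimination on the tert-butyl ester may be poor, since the two C3 substituents (ester and CH2O) are of similar size, or the hindered alkene may be reduced only slowly. The fallback uses carboxylate-directed hydrogenation instead. Setting out from 7, cleavage of the tert-butyl ester (CF3CO2H, CH2Cl2) would give 7-(benzyloxy)-6,8-dimethoxy-2H-chromene-3-carboxylic acid F3. Hydrogenation of F3 with Ru(OAc)2(BINAP) (antipode chosen for the R acid; H2, MeOH) should give (R)-7-(benzyloxy)-6,8-dimethoxychroman-3-carboxylic acid F4. Reduction with BH3·SMe2 (THF) would give [(S)-7-(benzyloxy)-6,8-dimethoxychroman-3-yl]methanol F5. Oxidation of F5 with Dess–Martin periodinane to aldehyde 9 and Ohira–Bestmann homologation (K2CO3, MeOH) return the route at alkyne 10.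

Further compounds
F1 | step 8 | 4-{[(S)-7-(benzyloxy)-6,8-dimethoxychroman-3-yl]ethynyl}-4-hydroxy-2,3-dimethoxycyclobut-2-en-1-one | COC1=C(OC)C(O)(C#C[C@H]2COc3c(cc(OC)c(OCc4ccccc4)c3OC)C2)C1=O
F2 | step 10 | 2-{6-[(S)-7-(benzyloxy)-6,8-dimethoxychroman-3-yl]-2,3-dimethoxyphenyl}-4,4,5,5-tetramethyl-1,3,2-dioxaborolane | COc1ccc([C@H]2COc3c(cc(OC)c(OCc4ccccc4)c3OC)C2)c(B5OC(C)(C)C(C)(C)O5)c1OC
F3 | step 3 | 7-(benzyloxy)-6,8-dimethoxy-2H-chromene-3-carboxylic acid | OC(=O)C1=Cc2cc(OC)c(OCc3ccccc3)c(OC)c2OC1
F4 | step 3 | (R)-7-(benzyloxy)-6,8-dimethoxychroman-3-carboxylic acid | OC(=O)[C@H]1COc2c(cc(OC)c(OCc3ccccc3)c2OC)C1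
F5 | step 3 | [(S)-7-(benzyloxy)-6,8-dimethoxychroman-3-yl]methanol | OC[C@H]1COc2c(cc(OC)c(OCc3ccccc3)c2OC)C1
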